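**Plan**
Locants: C1 = quaternary oxirane carbon (bears C7H2OBz), C2 (OAc), C3 (OBz), C4=C5, C6 = oxirane CH; β = ring face carrying C7, α = face carrying the C1 oxygen.
Cuts, in retrosynthetic order: the C6–O oxirane bond (C1–O is kept), the three ester C–O bonds, the C4=C5/C6–O allylic pattern back to a C4 enone with C5=C6, the C3–O bond, and the C2–O bond.
Enabling feature: C1 with its oxygen and C7 is the quaternary carbon of a para-quinol ring C1–C6 whose enone arms C2=C3 and C6=C5 flank the C4 carbonyl; O2 is cis to C7, so O7 can pass an oxygen to C2 through one boron atom in a six-membered dioxaborinane.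
Forward order: arene → para-quinol carbocycle → dioxaborinane (C2–O) → acetonide → 5,6β-oxirane → C3–O → Wharton shift to C4=C5 with C6–OH → esters → 1,6α-oxirane closed last.
Stereochemistry: C1 and C2 together from catalyst choice between the enantiotopic enone arms plus the cis tether; C6 (anti to C1–OSi) and C3 (anti to C2–O) by substrate control; C6 is inverted in the final SN2 closure.

Key step: step 5

Assumption: the sense of arm selection by the cinchona thiourea cannot be fixed on paper; the quinidine-derived catalyst is written, and its quinine-derived pseudoenantiomer would be used if it gives the mirror-image boronate.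
TBS = tert-butyldimethylsilyl. Target locants (C1–C7, O1, O2, O7) and the α/β faces defined above are used for all compounds.

Step 1
Reactants: 1 4-hydroxybenzyl alcohol
Product: 2 4-{[(tert-butyldimethylsilyl)oxy]methyl}phenol
Conditions: TBSCl (1.05 equiv), imidazole, DMF, 0 °C
Reagents that add atoms: tert-butyldimethylsilyl chloride, CC(C)(C)[Si](C)(C)Cl
Why: Chemoselective O-silylation: with about one equivalent of silyl chloride and imidazole the primary benzylic hydroxyl is silylated in preference to the phenol, which must stay free for the oxidation.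

Step 2
Reactants: 2 4-{[(tert-butyldimethylsilyl)oxy]methyl}phenol
Product: 3 4-hydroxy-4-(TBS-oxymethyl)cyclohexa-2,5-dien-1-one (achiral para-quinol)
Conditions: PhI(OAc)2, MeCN/H2O (3:1), 0 °C
Reagents that add atoms: water, O
Why: Oxidative dearomatisation of a para-substituted phenol with a trivalent iodine reagent: water traps the phenoxonium ion at the substituted para carbon to give the achiral para-quinol, and the silyl ether keeps the primary oxygen out of a glycol cleavage.

Step 3
Reactants: 3 4-hydroxy-4-(TBS-oxymethyl)cyclohexa-2,5-dien-1-one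
Product: 4 4-(TBS-oxy)-4-(TBS-oxymethyl)cyclohexa-2,5-dien-1-one
Conditions: TBSOTf, 2,6-lutidine, CH2Cl2, −78 → 0 °C
Reagents that add atoms: tert-butyldimethylsilyl trifluoromethanesulfonate, CC(C)(C)[Si](C)(C)OS(=O)(=O)C(F)(F)F
Why: Silylation of a hindered tertiary alcohol with a silyl triflate and a hindered pyridine base; the dienone has no enolisable hydrogen, so only the C1 hydroxyl reacts.

Step 4
Reactants: 4 4-(TBS-oxy)-4-(TBS-oxymethyl)cyclohexa-2,5-dien-1-one
Product: 5 4-(TBS-oxy)-4-(hydroxymethyl)cyclohexa-2,5-dien-1-one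
Conditions: HF·pyridine, pyridine, THF, 0 °C
Reagents that add atoms: none
Why: Selective fluoride-mediated cleavage of a primary silyl ether in the presence of a far more hindered tertiary one; the non-basic medium avoids the C7 alkoxide that could expel formaldehyde with aromatisation.

Step 5
Reactants: 5 4-(TBS-oxy)-4-(hydroxymethyl)cyclohexa-2,5-dien-1-one; 6 phenylboronic acid
Product: 7 (4aR,8aS)-4a-(TBS-oxy)-2-phenyl-4a,8a-dihydro-4H-benzo[d][1,3,2]dioxaborinin-7(8H)-one (cis-fused dioxaborinane enone: O2–B(Ph)–O7 ring, C4 ketone, C5=C6, O2 β, C1–OTBS α)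
Conditions: 6 (1.3 equiv), N-[3,5-bis(trifluoromethyl)phenyl]-N'-(9-deoxy-epi-quinidin-9-yl)thiourea (20 mol %), 4 Å molecular sieves, toluene, 25 °C
Reagents that add atoms: phenylboronic acid (6), OB(O)c1ccccc1
Why: Proposed new method: phenylboronic acid should condense reversibly with the C7 hydroxyl of 5 to a hemiester whose remaining B–OH, activated by the quinuclidine nitrogen of the catalyst while the thiourea hydrogen-bonds the C4 carbonyl, adds to C2 of one enone arm, the enolate then being protonated at C3. The closest known reaction type is the amine–thiourea-catalysed intramolecular oxa-Michael addition of boronic acid hemiesters of γ- and δ-hydroxy enones, combined here with the known desymmetrisation of 4,4-disubstituted cyclohexadienones by a tethered oxygen nucleophile. The dioxaborinane ring (C1–C7–O–B–O–C2) closes by 6-exo-trig conjugate addition. C2 is set by the tether, which can reach only the dienone face that carries C7, so the ring fusion is cis and O2 lies trans to the C1 silyloxy group; C1 becomes stereogenic because the chiral catalyst picks one of the two enantiotopic arms, which fixes the absolute configuration of both centres at once. The step needs that enantiotopic-group selection and a single addition: the silyl ether on O1 rules out a five-membered boronate between O1 and O7 and leaves O7 as the only tether, and the cyclic boronate formed has no B–OH left for the second enone.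

Step 6
Reactants: 7 cis-fused dioxaborinane enone
Product: 9 acetonide enone (O2,O7-isopropylidene, cis-fused 1,3-dioxane; C1–OTBS α; C4 ketone; C5=C6), via diol enone 8 (not isolated)
Conditions: 2,2-dimethoxypropane (excess), MeOH (5 equiv), PPTS (cat.), acetone, 25 °C
Reagents that add atoms: 2,2-dimethoxypropane, COC(C)(C)OC
Why: Acid-catalysed transesterification of the boronic ester with methanol followed by acetalisation of the freed cis-1,3-diol (protecting-group interchange); the isopropylidene acetal, unlike the arylboronate, tolerates the peroxide, amide base and hydrazine used next, and no stereocentre is touched.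

Step 7
Reactants: 9 acetonide enone
Product: 10 5,6β-epoxy ketone (acetonide, C1–OTBS α, C4 ketone, C3H2)
Conditions: 30% H2O2, benzyltrimethylammonium hydroxide (cat.), THF, 0 °C
Reagents that add atoms: hydrogen peroxide, OO
Why: Weitz–Scheffer nucleophilic epoxidation: hydroperoxide should add axially to C6 anti to the pseudoaxial C1 silyloxy group (the acetal holds C1–OSi and C2–O trans-diaxial) and the enolate closes on oxygen, which places the 5,6-oxirane on the β face and sets C6.

Step 8
Reactants: 10 5,6β-epoxy ketone
Product: 13 3α-hydroxy-5,6β-epoxy ketone (ketol; C3–OH trans to O2), via trimethylsilyl enol ether 11 (not isolated), via 3α-trimethylsilyloxy ketone 12 (not isolated)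
Conditions: LiN(iPr)2, Me3SiCl, THF, −78 °C; then mCPBA, NaHCO3, CH2Cl2, −20 °C; then Et3N·3HF, THF, 0 °C
Reagents that add atoms: 3-chloroperbenzoic acid, OOC(=O)c1cccc(Cl)c1
Why: Rubottom oxidation: kinetic C3 deprotonation with in situ silylation gives the only possible enol ether without β-elimination of O2, and the peracid should attack it anti to the adjacent axial C2–O bond, as peracids do with cyclic enol ethers that carry an allylic alkoxy group, so that the C3 hydroxyl ends up α, trans to O2.

Step 9
Reactants: 13 3α-hydroxy-5,6β-epoxy ketone; 14 benzoyl chloride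
Product: 15 3α-benzoyloxy-5,6β-epoxy ketone
Conditions: 14 (1.2 equiv), pyridine, DMAP (cat.), CH2Cl2, 0 °C
Reagents that add atoms: benzoyl chloride (14), O=C(Cl)c1ccccc1
Why: Pyridine/DMAP-mediated O-benzoylation of the secondary ketol hydroxyl, mild enough to leave the C3 stereocentre and the β-alkoxy ketone untouched.

Step 10
Reactants: 15 3α-benzoyloxy-5,6β-epoxy ketone
Product: 16 allylic alcohol (C4=C5, C6–OH β, C3–OBz α, acetonide, C1–OTBS α)
Conditions: N2H4·H2O (3 equiv), AcOH (cat.), MeOH, 0 → 25 °C
Reagents that add atoms: none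
Why: Wharton transposition: the C4 hydrazone opens the C5–O bond of the oxirane and loses N2, which gives the C4=C5 alkene and the C6 carbinol with the C6–O bond, and hence its β configuration (trans to the C1 oxygen), unchanged; the short acetic acid-buffered exposure should spare the benzoate.

Step 11
Reactants: 16 allylic alcohol
Product: 17 6-O-TBS ether of 16 (C1–OTBS α, C6–OTBS β, acetonide, C3–OBz α)
Conditions: TBSOTf, 2,6-lutidine, CH2Cl2, −78 → 0 °C
Reagents that add atoms: tert-butyldimethylsilyl trifluoromethanesulfonate, CC(C)(C)[Si](C)(C)OS(=O)(=O)C(F)(F)F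
Why: Silyl triflate silylation of a hindered secondary allylic alcohol, so that the C6 oxygen stays masked while O7 and O2 are acylated.

Step 12
Reactants: 17 6-O-TBS ether
Product: 18 2,7-diol (C2–OH β, C7–OH, C3–OBz α, C1–OTBS α, C6–OTBS β, C4=C5)
Conditions: PPTS, MeOH, 25 °C
Reagents that add atoms: none
Why: Acid-catalysed methanolysis (transacetalisation) of the cis-fused isopropylidene acetal, which is much faster than cleavage of the tertiary and the hindered secondary TBS ethers under pyridinium tosylate catalysis.

Step 13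
Reactants: 18 2,7-diol; 14 benzoyl chloride
Product: 20 2-O-acetyl-3,7-di-O-benzoyl-1,6-bis-O-TBS compound, via 7-O-benzoate 19 (not isolated)
Conditions: 14 (1.1 equiv), pyridine, CH2Cl2, −20 → 0 °C; then Ac2O, DMAP, 0 → 25 °C
Reagents that add atoms: benzoyl chloride (14), O=C(Cl)c1ccccc1; acetic anhydride, CC(=O)OC(C)=O
Why: Sequential acylation in one flask: the primary C7 hydroxyl is benzoylated selectively at low temperature, then DMAP-catalysed acetylation esterifies the hindered secondary C2 hydroxyl.

Step 14
Reactants: 20 triester bis-silyl ether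
Product: 21 triester trans-1,6-diol (C1–OH α, C6–OH β, C2–OAc β, C3–OBz α, C7–OBz, C4=C5)
Conditions: 48% aq. HF, MeCN, 0 → 25 °C
Reagents that add atoms: none
Why: Fluoride-mediated cleavage of both silyl ethers with aqueous HF in acetonitrile, an acidic medium in which the three esters do not migrate, unveils the trans-1,6-diol.

Step 15
Reactants: 21 triester trans-1,6-diol
Product: 22 [(1S,2S,3R,6S)-2-acetoxy-3-(benzoyloxy)-7-oxabicyclo[4.1.0]hept-4-en-1-yl]methyl benzoate (target)
Conditions: PPh3, DIAD, toluene, 0 → 25 °C
Reagents that add atoms: none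
Why: Mitsunobu cyclodehydration of a trans-1,2-diol: the secondary allylic C6 hydroxyl is activated as its oxyphosphonium and displaced by the tertiary C1 oxygen with inversion at C6 (C1 cannot be the electrophile), which closes the oxirane on the α face, trans to the C2 acetate, under neutral conditions that leave the esters in place.

**Compound list**
1 | 4-hydroxybenzyl alcohol | OCc1ccc(O)cc1 | starting material
2 | 4-{[(tert-butyldimethylsilyl)oxy]methyl}phenol | CC(C)(C)[Si](C)(C)OCc1ccc(O)cc1 | intermediate
3 | 4-hydroxy-4-(TBS-oxymethyl)cyclohexa-2,5-dien-1-one | CC(C)(C)[Si](C)(C)OCC1(O)C=CC(=O)C=C1 | intermediate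
4 | 4-(TBS-oxy)-4-(TBS-oxymethyl)cyclohexa-2,5-dien-1-one | CC(C)(C)[Si](C)(C)OCC1(O[Si](C)(C)C(C)(C)C)C=CC(=O)C=C1 | intermediate
5 | 4-(TBS-oxy)-4-(hydroxymethyl)cyclohexa-2,5-dien-1-one (key-step precursor) | O=C1C=CC(CO)(O[Si](C)(C)C(C)(C)C)C=C1 | intermediate
6 | phenylboronic acid | OB(O)c1ccccc1 | starting material
7 | (4aR,8aS)-4a-(TBS-oxy)-2-phenyl-4a,8a-dihydro-4H-benzo[d][1,3,2]dioxaborinin-7(8H)-one (cis-fused dioxaborinane enone, key-step product) | O=C1C[C@@H]2OB(c3ccccc3)OC[C@]2(O[Si](C)(C)C(C)(C)C)C=C1 | intermediate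
8 | diol enone (C2–OH β, C7–OH, C1–OTBS α, C4 ketone, C5=C6) | O=C1C[C@H](O)[C@@](CO)(O[Si](C)(C)C(C)(C)C)C=C1 | intermediate
9 | acetonide enone (O2,O7-isopropylidene, C1–OTBS α, C4 ketone, C5=C6) | O=C1C[C@@H]2OC(C)(C)OC[C@]2(O[Si](C)(C)C(C)(C)C)C=C1 | intermediate
10 | 5,6β-epoxy ketone (acetonide, C1–OTBS α) | O=C1C[C@@H]2OC(C)(C)OC[C@]2(O[Si](C)(C)C(C)(C)C)[C@@H]3O[C@H]13 | intermediate
11 | trimethylsilyl enol ether of 10 (C3=C4–OSiMe3) | C[Si](C)(C)OC1=C[C@@H]2OC(C)(C)OC[C@]2(O[Si](C)(C)C(C)(C)C)[C@@H]3O[C@H]13 | intermediate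
12 | 3α-trimethylsilyloxy-5,6β-epoxy ketone | O=C1[C@@H](O[Si](C)(C)C)[C@@H]2OC(C)(C)OC[C@]2(O[Si](C)(C)C(C)(C)C)[C@@H]3O[C@H]13 | intermediate
13 | 3α-hydroxy-5,6β-epoxy ketone (ketol) | O=C1[C@@H](O)[C@@H]2OC(C)(C)OC[C@]2(O[Si](C)(C)C(C)(C)C)[C@@H]3O[C@H]13 | intermediate
14 | benzoyl chloride | O=C(Cl)c1ccccc1 | starting material
15 | 3α-benzoyloxy-5,6β-epoxy ketone | O=C1[C@@H](OC(=O)c4ccccc4)[C@@H]2OC(C)(C)OC[C@]2(O[Si](C)(C)C(C)(C)C)[C@@H]3O[C@H]13 | intermediate
16 | allylic alcohol (C4=C5, C6–OH β, C3–OBz α, acetonide, C1–OTBS α) | O[C@@H]1C=C[C@@H](OC(=O)c2ccccc2)[C@@H]2OC(C)(C)OC[C@]12O[Si](C)(C)C(C)(C)C | intermediate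
17 | 6-O-TBS ether of 16 | CC(C)(C)[Si](C)(C)O[C@@H]1C=C[C@@H](OC(=O)c2ccccc2)[C@@H]2OC(C)(C)OC[C@]12O[Si](C)(C)C(C)(C)C | intermediate
18 | 2,7-diol (C3–OBz α, C1–OTBS α, C6–OTBS β) | CC(C)(C)[Si](C)(C)O[C@@H]1C=C[C@@H](OC(=O)c2ccccc2)[C@H](O)[C@@]1(CO)O[Si](C)(C)C(C)(C)C | intermediate
19 | 7-O-benzoate with free C2–OH | CC(C)(C)[Si](C)(C)O[C@@H]1C=C[C@@H](OC(=O)c2ccccc2)[C@H](O)[C@@]1(COC(=O)c2ccccc2)O[Si](C)(C)C(C)(C)C | intermediate
20 | 2-O-acetyl-3,7-di-O-benzoyl-1,6-bis-O-TBS compound | CC(C)(C)[Si](C)(C)O[C@@H]1C=C[C@@H](OC(=O)c2ccccc2)[C@H](OC(C)=O)[C@@]1(COC(=O)c2ccccc2)O[Si](C)(C)C(C)(C)C | intermediate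
21 | triester trans-1,6-diol | O[C@@H]1C=C[C@@H](OC(=O)c2ccccc2)[C@H](OC(C)=O)[C@@]1(COC(=O)c2ccccc2)O | intermediate
22 | [(1S,2S,3R,6S)-2-acetoxy-3-(benzoyloxy)-7-oxabicyclo[4.1.0]hept-4-en-1-yl]methyl benzoate | CC(=O)O[C@H]1[C@H](OC(=O)c2ccccc2)C=C[C@@H]2O[C@@]21COC(=O)c1ccccc1 | target

**Step count and risks**
Total steps: 15. Longest linear sequence: 15 steps, from 1 to 22 (the route is fully linear).

The three steps most likely to fail:

1. Step 5 (the step that carries the proposed new method). The catalyst may discriminate poorly between the two enantiotopic enone arms, the hemiester may turn over slowly, or the amine may induce retro-aldol loss of formaldehyde from 5 with aromatisation. The fallback uses known chemistry and sets out from 4. A desymmetrising conjugate borylation (CuCl, NaOtBu, a chiral ferrocenyl bisphosphine of the Josiphos type, B2pin2, MeOH, THF, 0 °C), in which the copper–boryl species should add to C2 of one arm anti to the C1 silyloxy group, would give the β-boryl enone F1. Oxidation with NaBO3·4H2O in THF/H2O, which proceeds with retention, would give the β-hydroxy enone F2. HF·pyridine would then remove the primary silyl ether to give diol 8, which is converted into 9 with 2,2-dimethoxypropane and PPTS as in step 6. The route is rejoined at 8.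

2. Step 8. The peracid may attack the enol ether with poor facial selectivity, or mainly from the β face, because the pseudoaxial C1 silyloxy group shields the α face at C3. The fallback sets out from 10: the same oxidation would then give the C3-epimeric ketol F3 (C3–OH β). Mitsunobu esterification with benzoic acid (PPh3, DIAD, PhCO2H, toluene) would invert C3 by SN2 displacement and give benzoate 15 directly, so C3 is set by inversion instead of facial choice. The route is rejoined at 15.

3. Step 10. Hydrazine may cleave or transfer the C3 benzoyl group, or the hydrazone may fragment sluggishly at the hindered ketone. The fallback sets out from 15. Reduction (NaBH4, CeCl3·7H2O, MeOH, −78 °C) would give the epoxy alcohol F4 (either C4 epimer serves), and 1,1'-thiocarbonyldiimidazole would convert it into the imidazolyl thiocarbonate F5. Bu3SnH/AIBN (toluene, 80 °C) would then generate the C4 radical, which opens the oxirane at C5–O and, after hydrogen transfer to the C6 alkoxy radical, gives 16. The route is rejoined at 16.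

**Further compounds**
F1 | step 5 | β-boryl enone (C2–Bpin β, C1–OTBS α, C7–OTBS, C4 ketone, C5=C6) | O=C1C[C@H](B2OC(C)(C)C(C)(C)O2)[C@@](CO[Si](C)(C)C(C)(C)C)(O[Si](C)(C)C(C)(C)C)C=C1
F2 | step 5 | β-hydroxy enone (C2–OH β, C1–OTBS α, C7–OTBS) | O=C1C[C@H](O)[C@@](CO[Si](C)(C)C(C)(C)C)(O[Si](C)(C)C(C)(C)C)C=C1
F3 | step 8 | C3-epimeric ketol (3β-hydroxy-5,6β-epoxy ketone) | O=C1[C@H](O)[C@@H]2OC(C)(C)OC[C@]2(O[Si](C)(C)C(C)(C)C)[C@@H]3O[C@H]13
F4 | step 10 | epoxy alcohol (C4–OH, either epimer; 3α-OBz, 5,6β-oxirane) | OC1[C@@H](OC(=O)c4ccccc4)[C@@H]2OC(C)(C)OC[C@]2(O[Si](C)(C)C(C)(C)C)[C@@H]3O[C@H]13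
F5 | step 10 | imidazolyl thiocarbonate of F4 | S=C(n1ccnc1)OC1[C@@H](OC(=O)c4ccccc4)[C@@H]2OC(C)(C)OC[C@]2(O[Si](C)(C)C(C)(C)C)[C@@H]3O[C@H]13
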